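## The problem

The target is a linear octamer of oxygenated benzene rings A to H (C48H34O28), joined by seven diaryl ether oxygens and carrying 21 free phenolic hydroxyls. It has no stereocentre, so nothing has to be set or relayed; the whole problem is regiochemistry. Ring A is a 2,4,6-trihydroxyphenyl ether and ring H a 3,4,5-trihydroxyphenyl ether. Rings B, D and F are tetraoxygenated; rings C, E and G are pentaoxygenated with a single C–H. In six of the seven ethers one of the two linked carbons is flanked by two oxygen-bearing carbons (A C1, C C2, D C4, E C2, F C4, G C2). Copper-mediated ether synthesis tolerates that crowding on the phenol but not on the aryl halide, so each bond dictates which partner is the nucleophile. The rings differ only in where the oxygens sit, so electrophilic substitution on a large oligomer cannot be selective and every ring must arrive with its pattern fixed. The free polyphenol is air-sensitive and is released only in the last step from a per-O-alkyl ether; the carbene complex and the ynol ether are labile and are made last in their branches. The feature that invites a ring synthesis is ring B: oxygen at C1, C3, C4 and C5, hydrogen at C2 and C6, and the C4 hydroxyl para to the C1 aryl ether. This is the hydroquinone monoether pattern that results when a carbene carbon (C1), a vinyl group (C2–C3), one CO (C4) and an alkyne (C5–C6) are joined in a Dötz benzannulation.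

## Retrosynthesis

**35 to 34.** All 21 O–alkyl bonds are cut last. The octamer is carried as ether 34 (twenty methyl ethers, one ethyl ether on ring B O3), which is inert to base, copper and peracid. The forward step needs only exhaustive BBr3 dealkylation, which leaves diaryl ethers intact.

**34 to 33 and 27.** The E C2–O–F C1 ether is cut. Of the three ethers near the middle, only this one has the favourable polarity: a crowded phenol on E C2 and an open halide on F C1. Cutting D–E or F–G instead would need a 2,6-dimethoxyaryl halide or an ortho-substituted halide on a pentaoxygenated ring. The cut gives pentamer phenol 33 and trimer bromide 27, and the forward coupling has one halide and one free hydroxyl.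

**33 to 31, then 30 and 24.** The ring E phenol of 33 is traced to aldehyde 31 (Baeyer–Villiger), and the C C2–O–D C1 ether is then cut to give trimer phenol 30 and dimer bromide 24. A ready-made D-to-H pentamer halide was considered, but it would require coupling a bromophenol (26) with a halide made from 27, that is, halide selectivity between two electronically equal rings. Carrying the ring E oxygen as a formyl group keeps exactly one halide and one hydroxyl in each coupling, and the assembly becomes 3 + 2 + 3.

**30 to 29 to 28.** These are protecting-group changes only. The ring B phenol of 28 is methylated before the benzyl group on ring C O2 is removed, so that 30 has a single free hydroxyl.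

**28 to 8 and 20 (key disconnection).** The C1–C6, C4–C5 and C3–C4 bonds of ring B are cut; C4 comes from a CO ligand. The neighbouring option, two Ullmann couplings on a ring B dihalide, is feasible and is kept as the fallback. The benzannulation is preferred because it delivers all four ring B oxygens and both ethers (to A and to C) from monocyclic parts, and because the crowded A C1–O bond is then formed on a carbene carbon rather than at a doubly flanked aryl carbon. The forward reaction must insert the alkyne regioselectively and must end in the phenol.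

**8 to 5 and 6; 5 to 1 and 2.** The carbene C–OAr bond is cut by acyl-type substitution, giving acylchromate 5 and commercial phenol 6. Acylchromate 5 comes from Cr(CO)6 (1) and acid chloride 2, so the (E)-enol ether geometry is bought. The (Z)-configured 2-alkoxyvinyllithium route would give the wrong geometry.

**20 to 17, then 15 and 16; 15 back to 9.** The two alkyne carbons come from trichloroethylene 16 through dichlorovinyl ether 17. Phenol 15 needs a benzyl group on the crowded O2 and a free O1. It comes from 3,4,5-trimethoxyphenol 9 by MOM protection (10), directed metalation and oxidation between OMOM and OMe (13), benzylation (14) and MOM removal.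

**27 to 26 and 22; 26 to 24 to 23, then 21 and 22.** The G C2–O–H C1 ether is cut to a crowded phenol (26) and open iodide 22. The D–E and F–G ethers are the awkward ones, since the non-crowded partner carbon has an ortho oxygen. They are solved once: crowded phenol 21 is coupled with the symmetrical iodide 22 to give 23, and the ortho oxygen is then introduced by formylation and Baeyer–Villiger oxidation (24, 26). The same dimer serves as the D–E unit (24) and the F–G unit (26).

## Roads not taken

**Alternative 1:** Ring A is cut at C2–C3 and C5–C6. Forward, dimethyl 2-(3-bromo-4,5-dimethoxyphenoxy)propanedioate A2 and dimethyl 3-oxopentanedioate A3 condense under NaOMe (double Claisen/Dieckmann) to give the benzenetriol diester A1.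
- Merits: the reagents are cheap, no transition metal is needed, and the crowded A C1–O bond exists before ring A does. The condensation type is classical and, as chemistry, safer than the chromium step chosen here.
- Weak points: ring A is the one ring that can be bought with its pattern in place (6). A1 still needs saponification, double decarboxylation and O-methylation of a phloroglucinol that also alkylates on carbon. Only one of the seven ethers is addressed.
- Comparison: this road is more reliable but builds less. The chosen plan accepts an untested step and in return forms ring B with two ethers at once.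

**Alternative 2:** Each pentaoxygenated ring is cut at C1–C6. Forward, the squarate-derived cyclobutenone A5 is heated; ring opening to a dienylketene and 6π closure (Moore rearrangement) give the GH phenol A4.
- Merits: the thermal rearrangement is well precedented. All five oxygens of ring G are placed in one ring-forming step, and the crowded G C2–O–H ether is made by substitution on a vinylogous ester rather than with copper. In precedent this road is stronger than the chosen key step, and it reaches a pentaoxygenated ring more directly than steps 9 to 11.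
- Weak points: the phenol of A4 sits at G C1, so the next ether (to the doubly flanked F C4) has the wrong polarity for copper coupling. The sequence must be run three times (rings C, E, G), each time with a regioselective vinyllithium addition to an unsymmetrical squarate. Rings B, D and F are untouched.
- Comparison: the chosen plan sets against this that every phenol it frees is at a crowded position, where the coupling polarity is right.

**Alternative 3:** Ring F is cut at C2–C3 and C1–C6. Forward, cyclobutenone A7 (carrying rings G and H) is heated with ynol ether A8 of ring E; vinylketene formation, [2+2] addition, ring opening and 6π closure (Danheiser benzannulation) give the EFGH tetramer A6.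
- Merits: the reaction is metal-free, alkoxyalkynes are established partners, and four rings are joined at a central ring. In precedent and convergence this road is better than the chosen one.
- Weak points: A7 is itself a multi-step problem (a 4-aryloxycyclobutenone carrying two rings). A6 must grow towards ring D from the benzylated E O1, an open phenol that would have to be arylated by the doubly flanked D C4, which is the unfavourable polarity.
- Comparison: the chosen plan answers with monocyclic key-step precursors and with later couplings that all pair a crowded phenol with an open halide.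

Key step: step 13

Remark on the chemistry: ring B O3 is carried as an ethyl ether (all other hydroxyls as methyl ethers) because the commercial (E)-enol ether acid chloride is the ethoxy compound 2; BBr3 removes ethyl and methyl alike, so the target is unchanged.

## Route

Step 1
Reactants: 1 chromium hexacarbonyl; 2 (E)-3-ethoxyprop-2-enoyl chloride
Product: 5 tetramethylammonium pentacarbonyl[(E)-3-ethoxyprop-2-enoyl]chromate, via disodium pentacarbonylchromate 3 (not isolated), via sodium acylchromate 4 (not isolated)
Conditions: NaC10H8 (2 equiv), THF, −78 °C; then 2, −78 to 0 °C; then Me4NBr, degassed H2O, 0 °C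
Reagents that add atoms: tetramethylammonium bromide, C[N+](C)(C)C.[Br-]
Why: Two-electron reduction of Cr(CO)6 gives the pentacarbonylchromate dianion, which is acylated at the metal by the acid chloride (a known route to acylchromates); the (E) geometry of 2 is carried over unchanged, and cation exchange gives the storable ammonium salt.

Step 2
Reactants: 5 tetramethylammonium pentacarbonyl[(E)-3-ethoxyprop-2-enoyl]chromate; 6 2,4,6-trimethoxyphenol
Product: 8 pentacarbonyl[(E)-3-ethoxy-1-(2,4,6-trimethoxyphenoxy)prop-2-enylidene]chromium, via acetoxycarbene complex 7 (not isolated)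
Conditions: AcBr, CH2Cl2, −40 °C; then 6, −40 to 0 °C
Reagents that add atoms: none
Why: O-Acylation of the acylchromate gives the highly electrophilic acetoxycarbene, on which the phenol displaces acetate by addition–elimination at the carbene carbon (acyl-type substitution of Fischer carbenes, known for alcohols and phenols). The crowded A C1–O bond is thus made on an sp2 carbene carbon.

Step 3
Reactants: 9 3,4,5-trimethoxyphenol
Product: 10 1,2,3-trimethoxy-5-(methoxymethoxy)benzene
Conditions: MOMCl, i-Pr2NEt, CH2Cl2, 0 °C to rt
Reagents that add atoms: chloromethyl methyl ether, COCCl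
Why: Williamson-type O-alkylation; the MOM ether also serves as the directing group for step 4.

Step 4
Reactants: 10 1,2,3-trimethoxy-5-(methoxymethoxy)benzene
Product: 13 2,3,4-trimethoxy-6-(methoxymethoxy)phenol, via aryllithium 11 (not isolated), via dimethyl arylboronate 12 (not isolated)
Conditions: n-BuLi, THF, 0 °C; B(OMe)3, −78 °C to rt; 30% H2O2, AcOH, 0 °C
Reagents that add atoms: hydrogen peroxide, OO
Why: Directed ortho-metalation; the two ring hydrogens are equivalent and each lies between OMOM and OMe, so lithiation is unambiguous. Borylation and peroxide oxidation (carbon-to-oxygen 1,2-shift) install the fifth oxygen.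

Step 5
Reactants: 13 2,3,4-trimethoxy-6-(methoxymethoxy)phenol
Product: 14 2-(benzyloxy)-3,4,5-trimethoxy-1-(methoxymethoxy)benzene
Conditions: BnBr, K2CO3, DMF, rt to 50 °C
Reagents that add atoms: benzyl bromide, BrCc1ccccc1
Why: Williamson benzylation of the crowded phenol with a reactive primary benzylic halide.

Step 6
Reactants: 14 2-(benzyloxy)-3,4,5-trimethoxy-1-(methoxymethoxy)benzene
Product: 15 2-(benzyloxy)-3,4,5-trimethoxyphenol
Conditions: HCl (2 M), MeOH, 40 °C
Reagents that add atoms: none
Why: Acid-catalysed acetal exchange removes the MOM group; benzyl and methyl ethers are inert.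

Step 7
Reactants: 15 2-(benzyloxy)-3,4,5-trimethoxyphenol; 16 trichloroethylene
Product: 17 2-(benzyloxy)-1-{[(E)-1,2-dichloroethenyl]oxy}-3,4,5-trimethoxybenzene
Conditions: K2CO3, DMF, 70 °C
Reagents that add atoms: none
Why: Base-mediated vinylic substitution of the phenoxide on trichloroethylene gives the (E)-1,2-dichlorovinyl ether, the standard precursor of ynol ethers and known for phenols.

Step 8
Reactants: 17 2-(benzyloxy)-1-{[(E)-1,2-dichloroethenyl]oxy}-3,4,5-trimethoxybenzene
Product: 20 2-(benzyloxy)-1-(ethynyloxy)-3,4,5-trimethoxybenzene, via chloroethynyl ether 18 (not isolated), via lithium acetylide 19 (not isolated)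
Conditions: n-BuLi (2.3 equiv), Et2O, −78 to −40 °C; H2O, −78 °C; cold work-up, used at once
Reagents that add atoms: none
Why: Dehydrochlorination to the chloroalkyne, chlorine–lithium exchange and cold protonation (the established dichlorovinyl ether route to ynol ethers). An aryl ynol ether has no β-hydrogen for retro-ene loss of ketene but polymerises on storage, so it is used immediately as a cold solution.

Step 9
Reactants: 21 4-bromo-2,6-dimethoxyphenol; 22 5-iodo-1,2,3-trimethoxybenzene
Product: 23 5-bromo-1,3-dimethoxy-2-(3,4,5-trimethoxyphenoxy)benzene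
Conditions: CuI (10 mol%), picolinic acid (20 mol%), K3PO4, DMSO, 90 °C; 22 in excess (1.5 equiv)
Reagents that add atoms: none
Why: Ullmann diaryl ether synthesis between a 2,6-disubstituted phenol and an unhindered aryl iodide. The C–Br bond para to the phenoxide oxygen is deactivated, and excess iodide outcompetes the product bromide.

Step 10
Reactants: 23 5-bromo-1,3-dimethoxy-2-(3,4,5-trimethoxyphenoxy)benzene
Product: 24 6-(4-bromo-2,6-dimethoxyphenoxy)-2,3,4-trimethoxybenzaldehyde
Conditions: Cl2CHOMe, TiCl4, CH2Cl2, −78 to 0 °C; ice/1 M HCl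
Reagents that add atoms: dichloromethyl methyl ether, COC(Cl)Cl; water, O
Why: Rieche formylation; the two equivalent free positions of the trimethoxyphenoxy ring have oxygen donors at both ortho positions and the para position. The hydrogens of the brominated ring have one donor fewer and an ortho bromine, so a single aldehyde is expected.

Step 11
Reactants: 24 6-(4-bromo-2,6-dimethoxyphenoxy)-2,3,4-trimethoxybenzaldehyde
Product: 26 6-(4-bromo-2,6-dimethoxyphenoxy)-2,3,4-trimethoxyphenol, via aryl formate 25 (not isolated)
Conditions: mCPBA, NaHCO3, CH2Cl2, 0 °C to rt; then K2CO3 (cat.), MeOH, rt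
Reagents that add atoms: 3-chloroperoxybenzoic acid, OOC(=O)c1cccc(Cl)c1
Why: Baeyer–Villiger oxidation with aryl migration (favoured for a 2,4,6-trioxygenated benzaldehyde), then methanolysis of the formate; overall a Dakin-type aldehyde-to-phenol exchange.

Step 12
Reactants: 26 6-(4-bromo-2,6-dimethoxyphenoxy)-2,3,4-trimethoxyphenol; 22 5-iodo-1,2,3-trimethoxybenzene
Product: 27 5-bromo-1,3-dimethoxy-2-[3,4,5-trimethoxy-2-(3,4,5-trimethoxyphenoxy)phenoxy]benzene
Conditions: CuI (10 mol%), picolinic acid (20 mol%), K3PO4, DMSO, 90 °C; 22 in excess (2 equiv)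
Reagents that add atoms: none
Why: Ullmann coupling of the crowded phenol with the open aryl iodide; the iodide reacts faster than the aryl bromide of 26 and 27 and is used in excess.

Step 13
Reactants: 8 pentacarbonyl[(E)-3-ethoxy-1-(2,4,6-trimethoxyphenoxy)prop-2-enylidene]chromium; 20 2-(benzyloxy)-1-(ethynyloxy)-3,4,5-trimethoxybenzene
Product: 28 2-[2-(benzyloxy)-3,4,5-trimethoxyphenoxy]-6-ethoxy-4-(2,4,6-trimethoxyphenoxy)phenol
Conditions: 20 (1.5 equiv), THF (0.05 M), 45–50 °C, argon; then air, rt
Reagents that add atoms: none
Why: Proposed new method: thermal loss of one CO from the zerovalent chromium carbene 8 opens a site for the ynol ether, which inserts with its CH terminus bonding to the carbene carbon (C1–C6); the steric rule for terminal alkynes and the polarisation of the ynol ether (nucleophilic CH carbon, electrophilic carbene carbon) point the same way. CO insertion then gives a vinylketene complex whose ketene carbon is attached to the aryloxy-bearing alkyne carbon (C4–C5), and 6π electrocyclisation onto the ethoxyvinyl terminus (C3–C4) gives a cyclohexadienone that tautomerises to the phenol; air removes the chromium. The closest known reaction type is the Dötz benzannulation of alkenyl(alkoxy)carbene chromium complexes with terminal alkynes, which gives 4-alkoxyphenols with the alkyne substituent next to the new hydroxyl; new here is the combination of an aryloxy carbene, a 3-alkoxyvinyl group and an aryl ynol ether. Ring B is closed as a six-membered carbocycle by thermal disrotatory 6π electrocyclisation of a dienylketene, every ring atom coming from an open-chain partner; no stereocentre is formed. The step needs regioselective insertion, secured as stated, and phenol formation in preference to cyclobutenone, furan or CO-free cyclopentadiene products. An alkenyl rather than aryl carbene, the (E)-enol ether with its substituent turned outward, the weakly donating aryloxy group (easier CO loss) and THF as solvent all favour the phenol.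

Step 14
Reactants: 28 2-[2-(benzyloxy)-3,4,5-trimethoxyphenoxy]-6-ethoxy-4-(2,4,6-trimethoxyphenoxy)phenol
Product: 29 2-(benzyloxy)-1-[3-ethoxy-2-methoxy-5-(2,4,6-trimethoxyphenoxy)phenoxy]-3,4,5-trimethoxybenzene
Conditions: MeI, K2CO3, DMF, 40 °C
Reagents that add atoms: iodomethane, CI
Why: Williamson methylation caps the ring B phenol so that the ring C oxygen is the only free hydroxyl after step 15.

Step 15
Reactants: 29 2-(benzyloxy)-1-[3-ethoxy-2-methoxy-5-(2,4,6-trimethoxyphenoxy)phenoxy]-3,4,5-trimethoxybenzene
Product: 30 6-[3-ethoxy-2-methoxy-5-(2,4,6-trimethoxyphenoxy)phenoxy]-2,3,4-trimethoxyphenol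
Conditions: H2 (1 atm), Pd/C, EtOAc–MeOH, rt
Reagents that add atoms: none
Why: Hydrogenolysis of the benzyl ether; alkyl aryl and diaryl ethers are untouched and no halide is present.

Step 16
Reactants: 30 6-[3-ethoxy-2-methoxy-5-(2,4,6-trimethoxyphenoxy)phenoxy]-2,3,4-trimethoxyphenol; 24 6-(4-bromo-2,6-dimethoxyphenoxy)-2,3,4-trimethoxybenzaldehyde
Product: 31 ABCDE pentamer aldehyde, 6-(4-{6-[3-ethoxy-2-methoxy-5-(2,4,6-trimethoxyphenoxy)phenoxy]-2,3,4-trimethoxyphenoxy}-2,6-dimethoxyphenoxy)-2,3,4-trimethoxybenzaldehyde
Conditions: CuI (20 mol%), picolinic acid (40 mol%), K3PO4, DMSO, 110 °C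
Reagents that add atoms: none
Why: Ullmann coupling of the crowded ring C phenol with the unhindered aryl bromide of ring D; one halide and one hydroxyl are present, and the non-enolisable aldehyde tolerates anhydrous K3PO4.

Step 17
Reactants: 31 ABCDE pentamer aldehyde
Product: 33 ABCDE pentamer phenol, 6-(4-{6-[3-ethoxy-2-methoxy-5-(2,4,6-trimethoxyphenoxy)phenoxy]-2,3,4-trimethoxyphenoxy}-2,6-dimethoxyphenoxy)-2,3,4-trimethoxyphenol, via pentamer formate 32 (not isolated)
Conditions: mCPBA (1.2 equiv), NaHCO3, CH2Cl2, 0 °C; then K2CO3 (cat.), degassed MeOH, rt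
Reagents that add atoms: 3-chloroperoxybenzoic acid, OOC(=O)c1cccc(Cl)c1
Why: Baeyer–Villiger oxidation and formate methanolysis as in step 11 unmask the ring E phenol; buffered peracid at 0 °C lets the fast aldehyde oxidation outrun attack on the electron-rich rings.

Step 18
Reactants: 33 ABCDE pentamer phenol; 27 5-bromo-1,3-dimethoxy-2-[3,4,5-trimethoxy-2-(3,4,5-trimethoxyphenoxy)phenoxy]benzene
Product: 34 per-O-alkyl octamer (rings A to H; ethyl ether at ring B O3, twenty methyl ethers)
Conditions: CuI (20 mol%), picolinic acid (40 mol%), K3PO4, DMSO, 110 °C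
Reagents that add atoms: none
Why: Ullmann coupling with the same polarity as step 16 (crowded ring E phenol, open ring F bromide); no other halide or free hydroxyl is present.

Step 19
Reactants: 34 per-O-alkyl octamer
Product: 35 CNP0175816.0, the free octameric polyphenol
Conditions: BBr3 (45 equiv), CH2Cl2, −78 °C to rt, argon; then MeOH/H2O, 0 °C
Reagents that add atoms: none
Why: BBr3 dealkylation: bromide attacks the O-alkyl carbon of each boron-complexed ether, cleaving the methyl and ethyl ethers, while the diaryl ether C–O bonds are not cleaved.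

## Compound list

1 | chromium hexacarbonyl | O=C=[Cr](=C=O)(=C=O)(=C=O)(=C=O)=C=O | starting material
2 | (E)-3-ethoxyprop-2-enoyl chloride | CCO/C=C/C(=O)Cl | starting material
3 | disodium pentacarbonylchromate, Na2Cr(CO)5 | [Na+].[Na+].O=C=[Cr-2](=C=O)(=C=O)(=C=O)=C=O | intermediate (not isolated)
4 | sodium pentacarbonyl[(E)-3-ethoxyprop-2-enoyl]chromate | [Na+].CCO/C=C/C([O-])=[Cr](=C=O)(=C=O)(=C=O)(=C=O)=C=O | intermediate (not isolated)
5 | tetramethylammonium pentacarbonyl[(E)-3-ethoxyprop-2-enoyl]chromate | C[N+](C)(C)C.CCO/C=C/C([O-])=[Cr](=C=O)(=C=O)(=C=O)(=C=O)=C=O | intermediate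
6 | 2,4,6-trimethoxyphenol | COc1cc(OC)c(O)c(OC)c1 | starting material
7 | pentacarbonyl[(E)-1-acetoxy-3-ethoxyprop-2-enylidene]chromium | CCO/C=C/C(OC(C)=O)=[Cr](=C=O)(=C=O)(=C=O)(=C=O)=C=O | intermediate (not isolated)
8 | pentacarbonyl[(E)-3-ethoxy-1-(2,4,6-trimethoxyphenoxy)prop-2-enylidene]chromium | CCO/C=C/C(Oc1c(OC)cc(OC)cc1OC)=[Cr](=C=O)(=C=O)(=C=O)(=C=O)=C=O | intermediate
9 | 3,4,5-trimethoxyphenol | COc1cc(O)cc(OC)c1OC | starting material
10 | 1,2,3-trimethoxy-5-(methoxymethoxy)benzene | COCOc1cc(OC)c(OC)c(OC)c1 | intermediate
11 | [2,3,4-trimethoxy-6-(methoxymethoxy)phenyl]lithium | COCOc1c([Li])c(OC)c(OC)c(OC)c1 | intermediate (not isolated)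
12 | dimethyl [2,3,4-trimethoxy-6-(methoxymethoxy)phenyl]boronate | COCOc1c(B(OC)OC)c(OC)c(OC)c(OC)c1 | intermediate (not isolated)
13 | 2,3,4-trimethoxy-6-(methoxymethoxy)phenol | COCOc1c(O)c(OC)c(OC)c(OC)c1 | intermediate
14 | 2-(benzyloxy)-3,4,5-trimethoxy-1-(methoxymethoxy)benzene | COCOc1cc(OC)c(OC)c(OC)c1OCc1ccccc1 | intermediate
15 | 2-(benzyloxy)-3,4,5-trimethoxyphenol | COc1cc(O)c(OCc2ccccc2)c(OC)c1OC | intermediate
16 | trichloroethylene | ClC=C(Cl)Cl | starting material
17 | 2-(benzyloxy)-1-{[(E)-1,2-dichloroethenyl]oxy}-3,4,5-trimethoxybenzene | Cl/C=C(/Cl)Oc1cc(OC)c(OC)c(OC)c1OCc1ccccc1 | intermediate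
18 | 2-(benzyloxy)-1-[(chloroethynyl)oxy]-3,4,5-trimethoxybenzene | ClC#COc1cc(OC)c(OC)c(OC)c1OCc1ccccc1 | intermediate (not isolated)
19 | lithium [2-(benzyloxy)-3,4,5-trimethoxyphenoxy]ethynide | [Li]C#COc1cc(OC)c(OC)c(OC)c1OCc1ccccc1 | intermediate (not isolated)
20 | 2-(benzyloxy)-1-(ethynyloxy)-3,4,5-trimethoxybenzene | C#COc1cc(OC)c(OC)c(OC)c1OCc1ccccc1 | intermediate
21 | 4-bromo-2,6-dimethoxyphenol | COc1cc(Br)cc(OC)c1O | starting material
22 | 5-iodo-1,2,3-trimethoxybenzene | COc1cc(I)cc(OC)c1OC | starting material
23 | 5-bromo-1,3-dimethoxy-2-(3,4,5-trimethoxyphenoxy)benzene | COc1cc(Br)cc(OC)c1Oc1cc(OC)c(OC)c(OC)c1 | intermediate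
24 | 6-(4-bromo-2,6-dimethoxyphenoxy)-2,3,4-trimethoxybenzaldehyde | COc1cc(Br)cc(OC)c1Oc1cc(OC)c(OC)c(OC)c1C=O | intermediate
25 | 6-(4-bromo-2,6-dimethoxyphenoxy)-2,3,4-trimethoxyphenyl formate | COc1cc(Br)cc(OC)c1Oc1cc(OC)c(OC)c(OC)c1OC=O | intermediate (not isolated)
26 | 6-(4-bromo-2,6-dimethoxyphenoxy)-2,3,4-trimethoxyphenol | COc1cc(Br)cc(OC)c1Oc1cc(OC)c(OC)c(OC)c1O | intermediate
27 | 5-bromo-1,3-dimethoxy-2-[3,4,5-trimethoxy-2-(3,4,5-trimethoxyphenoxy)phenoxy]benzene | COc1cc(Br)cc(OC)c1Oc1cc(OC)c(OC)c(OC)c1Oc1cc(OC)c(OC)c(OC)c1 | intermediate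
28 | 2-[2-(benzyloxy)-3,4,5-trimethoxyphenoxy]-6-ethoxy-4-(2,4,6-trimethoxyphenoxy)phenol (ABC trimer, ring B free at O4) | CCOc1cc(Oc2c(OC)cc(OC)cc2OC)cc(Oc2cc(OC)c(OC)c(OC)c2OCc2ccccc2)c1O | intermediate
29 | 2-(benzyloxy)-1-[3-ethoxy-2-methoxy-5-(2,4,6-trimethoxyphenoxy)phenoxy]-3,4,5-trimethoxybenzene | CCOc1cc(Oc2c(OC)cc(OC)cc2OC)cc(Oc2cc(OC)c(OC)c(OC)c2OCc2ccccc2)c1OC | intermediate
30 | 6-[3-ethoxy-2-methoxy-5-(2,4,6-trimethoxyphenoxy)phenoxy]-2,3,4-trimethoxyphenol (ABC trimer, ring C free at O2) | CCOc1cc(Oc2c(OC)cc(OC)cc2OC)cc(Oc2cc(OC)c(OC)c(OC)c2O)c1OC | intermediate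
31 | 6-(4-{6-[3-ethoxy-2-methoxy-5-(2,4,6-trimethoxyphenoxy)phenoxy]-2,3,4-trimethoxyphenoxy}-2,6-dimethoxyphenoxy)-2,3,4-trimethoxybenzaldehyde (ABCDE aldehyde) | CCOc1cc(Oc2c(OC)cc(OC)cc2OC)cc(Oc2cc(OC)c(OC)c(OC)c2Oc2cc(OC)c(Oc3cc(OC)c(OC)c(OC)c3C=O)c(OC)c2)c1OC | intermediate
32 | formate ester of 33 (ABCDE aryl formate, ring E O2 formylated) | CCOc1cc(Oc2c(OC)cc(OC)cc2OC)cc(Oc2cc(OC)c(OC)c(OC)c2Oc2cc(OC)c(Oc3cc(OC)c(OC)c(OC)c3OC=O)c(OC)c2)c1OC | intermediate (not isolated)
33 | 6-(4-{6-[3-ethoxy-2-methoxy-5-(2,4,6-trimethoxyphenoxy)phenoxy]-2,3,4-trimethoxyphenoxy}-2,6-dimethoxyphenoxy)-2,3,4-trimethoxyphenol (ABCDE phenol, ring E free at O2) | CCOc1cc(Oc2c(OC)cc(OC)cc2OC)cc(Oc2cc(OC)c(OC)c(OC)c2Oc2cc(OC)c(Oc3cc(OC)c(OC)c(OC)c3O)c(OC)c2)c1OC | intermediate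
34 | per-O-alkyl octamer A to H: every hydroxyl of 35 as methyl ether except ring B O3, which is an ethyl ether | CCOc1cc(Oc2c(OC)cc(OC)cc2OC)cc(Oc2cc(OC)c(OC)c(OC)c2Oc2cc(OC)c(Oc3cc(OC)c(OC)c(OC)c3Oc3cc(OC)c(Oc4cc(OC)c(OC)c(OC)c4Oc4cc(OC)c(OC)c(OC)c4)c(OC)c3)c(OC)c2)c1OC | intermediate
35 | CNP0175816.0: octamer of ether-linked rings A to H (A 2,4,6-trihydroxyphenyl; B 3,4-dihydroxy, ethers at C1 and C5; C, E, G 3,4,5-trihydroxy, ethers at C1 and C2; D, F 3,5-dihydroxy, ethers at C1 and C4; H 3,4,5-trihydroxyphenyl) | Oc1cc(O)c(Oc2cc(O)c(O)c(Oc3cc(O)c(O)c(O)c3Oc3cc(O)c(Oc4cc(O)c(O)c(O)c4Oc4cc(O)c(Oc5cc(O)c(O)c(O)c5Oc5cc(O)c(O)c(O)c5)c(O)c4)c(O)c3)c2)c(O)c1 | target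

## Step count and risk

Total: 19 steps. Longest linear sequence: 13 steps (9 to 35 through steps 3–8 and 13–19). Dimer 23 is made once and used twice (as 24 in step 16 and, through 26, in step 12).

**Step 13 (key step, proposed new method).** The most likely failure is that the nucleophilic ynol ether inserts into the carbene without the subsequent CO insertion, or adds to the electron-poor vinylcarbene in a [2+2] or conjugate sense. This would lead to stable dienylcarbene, cyclobutenone or cyclopentadiene-type products, or to alkyne oligomerisation, instead of the phenol. The same fallback applies if the crowded phenol 6 fails to substitute the labile acetoxycarbene in step 2. The fallback uses only known copper chemistry. It sets out from phenols 15 and 6 and returns at 29, bypassing steps 1, 2, 7, 8, 13 and 14. 2-Ethoxyphenol is brominated para to the hydroxyl (Bu4NBr3, CH2Cl2–MeOH) to 4-bromo-2-ethoxyphenol F1, iodinated ortho to the hydroxyl (I2, KI, aqueous NaHCO3) to 4-bromo-2-ethoxy-6-iodophenol F2, and O-methylated (MeI, K2CO3) to 5-bromo-1-ethoxy-3-iodo-2-methoxybenzene F3. Iodide-selective Ullmann coupling of F3 with 15 (CuI, picolinic acid, K3PO4, DMSO, 80 °C) gives 2-(benzyloxy)-1-(5-bromo-3-ethoxy-2-methoxyphenoxy)-3,4,5-trimethoxybenzene F4. Its unhindered bromide is then coupled with the crowded phenol 6 at 110 °C to give 29.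

**Step 12.** Loss of halide selectivity is the risk: once the iodide 22 is depleted, the phenoxide of 26 can attack the aryl bromide of another molecule of 26 or of 27 and form oligomers. The fallback sets out from 26 and returns at 27 without a new intermediate. It changes the coupling from a halide substitution to an oxidative Chan–Lam coupling of 26 with commercial 3,4,5-trimethoxyphenylboronic acid (Cu(OAc)2, pyridine, 4 Å molecular sieves, CH2Cl2, air, rt), to which aryl bromides are inert.

**Step 16 (step 18 has the same profile).** The phenoxide of 30 is flanked by an aryloxy and a methoxy group, and the electron-rich bromide adds slowly to copper. At the temperature then needed, protodebromination and degradation of the aldehyde can overtake C–O bond formation. The fallback changes the electrophile. It sets out from 23 and returns at 31. Copper-catalysed halogen exchange (CuI, NaI, trans-N,N′-dimethylcyclohexane-1,2-diamine, dioxane, 110 °C; done before the aldehyde is present so that the diamine is not consumed) gives 5-iodo-1,3-dimethoxy-2-(3,4,5-trimethoxyphenoxy)benzene F5. Rieche formylation as in step 10 gives 6-(4-iodo-2,6-dimethoxyphenoxy)-2,3,4-trimethoxybenzaldehyde F6, which should couple with 30 at 80–90 °C.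

**Step 19.** Twenty-one ethers must be cleaved. Incomplete dealkylation gives mixtures of partial ethers that are hard to separate from the very polar product, and the free polyphenol oxidises in air during chromatography. The fallback sets out from 34 and returns at 35. The crude BBr3 product is not purified but acetylated (Ac2O, pyridine) to the henicosaacetate F7, which is stable, soluble in organic solvents and purifiable on silica; under-cleaved material is recognised at this stage and recycled. Deacetylation (NaOMe cat., degassed MeOH, 0 °C, then acidic ion-exchange resin) then releases 35 under argon.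

## Further compounds

F1 | step 13 | 4-bromo-2-ethoxyphenol | CCOc1cc(Br)ccc1O
F2 | step 13 | 4-bromo-2-ethoxy-6-iodophenol | CCOc1cc(Br)cc(I)c1O
F3 | step 13 | 5-bromo-1-ethoxy-3-iodo-2-methoxybenzene | CCOc1cc(Br)cc(I)c1OC
F4 | step 13 | 2-(benzyloxy)-1-(5-bromo-3-ethoxy-2-methoxyphenoxy)-3,4,5-trimethoxybenzene | CCOc1cc(Br)cc(Oc2cc(OC)c(OC)c(OC)c2OCc2ccccc2)c1OC
F0 | step 12 | none | none
F5 | step 16 | 5-iodo-1,3-dimethoxy-2-(3,4,5-trimethoxyphenoxy)benzene | COc1cc(I)cc(OC)c1Oc1cc(OC)c(OC)c(OC)c1
F6 | step 16 | 6-(4-iodo-2,6-dimethoxyphenoxy)-2,3,4-trimethoxybenzaldehyde | COc1cc(I)cc(OC)c1Oc1cc(OC)c(OC)c(OC)c1C=O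
F7 | step 19 | henicosaacetate of 35 (all 21 hydroxyls acetylated) | CC(=O)Oc1cc(OC(C)=O)c(Oc2cc(OC(C)=O)c(OC(C)=O)c(Oc3cc(OC(C)=O)c(OC(C)=O)c(OC(C)=O)c3Oc3cc(OC(C)=O)c(Oc4cc(OC(C)=O)c(OC(C)=O)c(OC(C)=O)c4Oc4cc(OC(C)=O)c(Oc5cc(OC(C)=O)c(OC(C)=O)c(OC(C)=O)c5Oc5cc(OC(C)=O)c(OC(C)=O)c(OC(C)=O)c5)c(OC(C)=O)c4)c(OC(C)=O)c3)c2)c(OC(C)=O)c1
A1 | alternative 1 | dimethyl 5-(3-bromo-4,5-dimethoxyphenoxy)-2,4,6-trihydroxybenzene-1,3-dicarboxylate | COC(=O)c1c(O)c(C(=O)OC)c(O)c(Oc2cc(OC)c(OC)c(Br)c2)c1O
A2 | alternative 1 | dimethyl 2-(3-bromo-4,5-dimethoxyphenoxy)propanedioate | COC(=O)C(Oc1cc(OC)c(OC)c(Br)c1)C(=O)OC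
A3 | alternative 1 | dimethyl 3-oxopentanedioate | COC(=O)CC(=O)CC(=O)OC
A4 | alternative 2 | 3,4,5-trimethoxy-2-(3,4,5-trimethoxyphenoxy)phenol | Oc1cc(OC)c(OC)c(OC)c1Oc1cc(OC)c(OC)c(OC)c1
A5 | alternative 2 | 3,4-dimethoxy-4-(1-methoxyethenyl)-2-(3,4,5-trimethoxyphenoxy)cyclobut-2-en-1-one | C=C(OC)C1(OC)C(OC)=C(Oc2cc(OC)c(OC)c(OC)c2)C1=O
A6 | alternative 3 | EFGH tetramer, ring F free at O3 and ethylated at O5, ring E benzylated at O1 | Oc1cc(Oc2c(OCc3ccccc3)cc(OC)c(OC)c2OC)cc(OCC)c1Oc1cc(OC)c(OC)c(OC)c1Oc1cc(OC)c(OC)c(OC)c1
A7 | alternative 3 | 3-ethoxy-4-[3,4,5-trimethoxy-2-(3,4,5-trimethoxyphenoxy)phenoxy]cyclobut-2-en-1-one | CCOC1=CC(=O)C1Oc1cc(OC)c(OC)c(OC)c1Oc1cc(OC)c(OC)c(OC)c1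
A8 | alternative 3 | 1-(benzyloxy)-2-(ethynyloxy)-3,4,5-trimethoxybenzene | C#COc1c(OCc2ccccc2)cc(OC)c(OC)c1OC
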